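**Strategy.** Both cyclohexane units belong to the (3S,5S), i.e. ent-quinate, series, so the carbocycle is built from acyclic material. The plan rests on cutting ring A (the unit whose C1 carries the free tertiary hydroxyl and the ester carbonyl) between C4, the central carbinol, and C5, the carbon bearing the caffeoyloxy group. Ring-closing metathesis of a linear (S)-α-hydroxy-γ-keto ester with allyl and vinyl ketone termini forges C4=C5 as the olefin of a cyclohexenone. Its carbonyl then gives OH-3, and the new olefin gives the cis O4 and, by lactonisation onto C5, the trans O5. One epoxide serves both rings, which are joined through a thioester.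

Key step: step 3

Remark: quinate numbering is used for both rings (C1 quaternary; C3 the carbinol cis to OH-4; C5 the carbinol trans to OH-4). Ring A is the acyl unit, ring B the unit with the free acid. Both rings are read from the SMILES as (3S,5S), the mirror-image series of natural quinic acid. The aldol of step 2 is assumed to follow the facial sense known for pyruvate esters with this catalyst; otherwise the enantiomeric ligand is used.

Step 1
Reactants: 1 di-tert-butyl oxalate; 2 allylmagnesium bromide
Product: 3 tert-butyl 2-oxopent-4-enoate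
Conditions: 2 added to excess 1, THF/Et2O, −78 °C; AcOH quench at −78 °C
Reagents that add atoms: none
Why: Grignard mono-acylation of an oxalate; the magnesium hemiketal should persist at −78 °C, the bulky ester disfavours a second addition, and the cold acidic quench should keep the β,γ-double bond out of conjugation.

Step 2
Reactants: 3 tert-butyl 2-oxopent-4-enoate; 4 2-(trimethylsilyloxy)buta-1,3-diene
Product: 6 tert-butyl (2S)-2-hydroxy-4-oxo-2-(prop-2-en-1-yl)hex-5-enoate, via silyl ether 5 (not isolated)
Conditions: Cu(OTf)2/(S,S)-t-Bu-box (10 mol %), CH2Cl2, −78 °C; then 1 M HCl, THF, 0 °C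
Reagents that add atoms: none
Why: Bis(oxazoline)–copper-catalysed Mukaiyama aldol; the keto ester chelates divalent copper and the enolsilane should attack the open ketone face, setting the tertiary carbinol C1 as S under catalyst control.

Step 3
Reactants: 6 tert-butyl (2S)-2-hydroxy-4-oxo-2-(prop-2-en-1-yl)hex-5-enoate
Product: 7 tert-butyl (1S)-1-hydroxy-5-oxocyclohex-3-ene-1-carboxylate
Conditions: second-generation Hoveyda–Grubbs catalyst RuCl2(=CH-C6H4-2-OiPr)(H2IMes) (3 mol %), CH2Cl2 (0.005 M), 40 °C
Reagents that add atoms: none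
Why: The ruthenium alkylidene should load onto the allyl terminus, add across the vinyl ketone in a [2+2] cycloaddition and cyclorevert with loss of ethene (Chauvin mechanism). The closest known reaction type is ring-closing metathesis of allyl/enone dienes to cyclohex-2-enones. The six-membered carbocycle closes by forming C4=C5 (quinate numbering) between the vinyl ketone α-carbon and the allyl CH, with the olefin inside the new ring. No stereocentre is created and the C1 carbinol from step 2 is untouched. The step needs cyclisation to win over cross-metathesis and allyl isomerisation; high dilution, the gem-disubstituted C1 (Thorpe–Ingold effect) and the low tendency of the enone to homodimerise should secure this, and ethene loss makes it irreversible.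

Step 4
Reactants: 7 tert-butyl (1S)-1-hydroxy-5-oxocyclohex-3-ene-1-carboxylate
Product: 8 tert-butyl (1S,5S)-1,5-dihydroxycyclohex-3-ene-1-carboxylate
Conditions: (R)-2-methyl-CBS-oxazaborolidine (0.5 equiv), catecholborane (3 equiv), toluene, −78 °C; MeOH quench, pH 7 work-up
Reagents that add atoms: none
Why: Corey–Bakshi–Shibata 1,2-reduction; with the olefinic carbon as the large group the (R)-catalyst should give the (S)-allylic alcohol at C3, cis to OH-1, while catecholborane caps OH-1 as a borate that carries no hydride.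

Step 5
Reactants: 8 tert-butyl (1S,5S)-1,5-dihydroxycyclohex-3-ene-1-carboxylate
Product: 9 tert-butyl 4,5-epoxy-1,3-dihydroxycyclohexane-1-carboxylate (OH-1/OH-3/oxirane oxygen all cis; C3 S)
Conditions: mCPBA, NaHCO3, CH2Cl2, 0 °C
Reagents that add atoms: 3-chloroperoxybenzoic acid OOC(=O)c1cccc(Cl)c1
Why: Hydroxyl-directed (Henbest) peracid epoxidation; the allylic OH-3 and the homoallylic OH-1 lie on the same face and should deliver oxygen cis to themselves, setting C4 and C5.

Step 6
Reactants: 10 (E)-3,4-diacetoxycinnamic acid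
Product: 11 (E)-3,4-diacetoxycinnamoyl chloride
Conditions: (COCl)2, DMF (cat.), CH2Cl2, 0 °C → rt; concentrate, strip with toluene, store under argon
Reagents that add atoms: oxalyl chloride O=C(Cl)C(Cl)=O
Why: DMF-catalysed (Vilsmeier-type) conversion of a carboxylic acid into its chloride, which should leave the aryl acetates and the E-olefin untouched and give one batch of acylating agent for steps 7 and 10.

Step 7
Reactants: 9 epoxy diol; 11 (E)-3,4-diacetoxycinnamoyl chloride
Product: 12 tert-butyl 3-O-[(E)-3,4-diacetoxycinnamoyl]-4,5-epoxy-1-hydroxycyclohexane-1-carboxylate (ring B fragment)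
Conditions: 11 (1.05 equiv), pyridine, DMAP (cat.), CH2Cl2, −20 → 0 °C
Reagents that add atoms: none
Why: DMAP-catalysed acylation with an acid chloride; the secondary OH-3 should react far faster than the tertiary, ester-flanked OH-1, and no stereocentre is touched.

Step 8
Reactants: 9 epoxy diol
Product: 14 3,4-O-isopropylidene-ent-quinide (mirror image of quinide acetonide), via ent-quinide 13 (not isolated)
Conditions: TFA/CH2Cl2 (1:4), 0 °C, concentrate; then 2,2-dimethoxypropane, acetone, TsOH·H2O (cat.), rt
Reagents that add atoms: 2,2-dimethoxypropane COC(C)(C)OC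
Why: Acid-promoted intramolecular epoxide opening; the C1 ester carbonyl, on the face opposite the oxirane, should attack C5 in a 5-exo manner with inversion and lose isobutene to give the γ-lactone (O5 trans to O4), after which the cis-3,4-diol is ketalised.

Step 9
Reactants: 14 3,4-O-isopropylidene-ent-quinide
Product: 15 3,4-O-isopropylidene-1-O-trimethylsilyl-ent-quinide
Conditions: TMSCl, imidazole, DMF, rt
Reagents that add atoms: chlorotrimethylsilane C[Si](C)(C)Cl
Why: Silylation of the only free hydroxyl, so that the later acyl transfer cannot be intercepted by OH-1 of ring A.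

Step 10
Reactants: 15 silyl ether; 11 (E)-3,4-diacetoxycinnamoyl chloride
Product: 17 S-tert-butyl 5-O-[(E)-3,4-diacetoxycinnamoyl]-3,4-O-isopropylidene-1-O-trimethylsilyl-ent-thioquinate, via aluminium alkoxide 16 (not isolated)
Conditions: AlMe3, t-BuSH, CH2Cl2, 0 °C; add 15, 0 °C → rt; then pyridine, DMAP (cat.), 11 (excess), 0 °C; aqueous KNaC4H4O6 (potassium sodium tartrate) work-up
Reagents that add atoms: 2-methylpropane-2-thiol CC(C)(C)S; trimethylaluminium C[Al](C)C (its dimethylaluminium group is carried only by intermediate 16)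
Why: Aluminium thiolate opening of the lactone, driven by the Al–O bond, should free O5 as its aluminium alkoxide, which is acylated in the same flask before it can relactonise; the acyl–oxygen cleavage leaves C5 unchanged.

Step 11
Reactants: 17 ring A thioester; 12 ring B fragment
Product: 18 protected dimer (ring A acyl group of 17 esterified to OH-1 of 12)
Conditions: AgOTf (2 equiv), 2,6-di-tert-butyl-4-methylpyridine, 4 Å MS, CH2Cl2, 0 → 35 °C, dark
Reagents that add atoms: none
Why: Thioester-to-ester acyl transfer under thiophilic activation; monovalent silver binds sulfur and should make the acyl group electrophilic enough for the tertiary OH-1 of 12, while the hindered base buffers triflic acid and spares the epoxide, ketal and silyl ether.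

Step 12
Reactants: 18 protected dimer
Product: 20 CNP0107948.1 (target), via lactone 19 (not isolated)
Conditions: TFA/H2O (9:1), 0 °C → rt, concentrate; then 2 M HCl (aq)/THF (1:3), rt, several days
Reagents that add atoms: water O
Why: Acidolysis should remove the tert-butyl ester, silyl ether and ketal; the freed ring B carboxyl opens its epoxide at C5 from the face opposite the oxirane (trans O4/O5); dilute acid then hydrolyses the γ-lactone and the four aryl acetates, conditions that caffeoyl and 1-O-acyl quinate esters are expected to survive.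

**Compound list**
1 | di-tert-butyl oxalate | CC(C)(C)OC(=O)C(=O)OC(C)(C)C | starting material
2 | allylmagnesium bromide | C=CC[Mg]Br | starting material
3 | tert-butyl 2-oxopent-4-enoate | C=CCC(=O)C(=O)OC(C)(C)C | intermediate
4 | 2-(trimethylsilyloxy)buta-1,3-diene | C=CC(=C)O[Si](C)(C)C | starting material
5 | tert-butyl (2S)-4-oxo-2-(prop-2-en-1-yl)-2-(trimethylsilyloxy)hex-5-enoate | C[Si](C)(C)O[C@](C(=O)OC(C)(C)C)(CC(=O)C=C)CC=C | intermediate
6 | tert-butyl (2S)-2-hydroxy-4-oxo-2-(prop-2-en-1-yl)hex-5-enoate | O[C@](C(=O)OC(C)(C)C)(CC(=O)C=C)CC=C | intermediate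
7 | tert-butyl (1S)-1-hydroxy-5-oxocyclohex-3-ene-1-carboxylate | O[C@]1(C(=O)OC(C)(C)C)CC(=O)C=CC1 | intermediate
8 | tert-butyl (1S,5S)-1,5-dihydroxycyclohex-3-ene-1-carboxylate (hydroxyls cis) | O[C@]1(C(=O)OC(C)(C)C)C[C@H](O)C=CC1 | intermediate
9 | tert-butyl 4,5-epoxy-1,3-dihydroxycyclohexane-1-carboxylate (OH-1, OH-3, oxirane O cis; C3 S) | O[C@]1(C(=O)OC(C)(C)C)C[C@H](O)[C@@H]2O[C@@H]2C1 | intermediate
10 | (E)-3,4-diacetoxycinnamic acid | CC(=O)Oc1ccc(/C=C/C(=O)O)cc1OC(C)=O | starting material
11 | (E)-3,4-diacetoxycinnamoyl chloride | CC(=O)Oc1ccc(/C=C/C(=O)Cl)cc1OC(C)=O | intermediate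
12 | ring B fragment: 3-O-[(E)-3,4-diacetoxycinnamoyl] ester of 9 | O[C@]1(C(=O)OC(C)(C)C)C[C@H](OC(=O)/C=C/c3ccc(OC(C)=O)c(OC(C)=O)c3)[C@@H]2O[C@@H]2C1 | intermediate
13 | ent-quinide (1,5-lactone of (3S,5S)-quinic acid) | O[C@]1(C(=O)O2)C[C@H](O)[C@H](O)[C@@H]2C1 | intermediate
14 | 3,4-O-isopropylidene-ent-quinide | O[C@]1(C(=O)O2)C[C@@H]3OC(C)(C)O[C@@H]3[C@@H]2C1 | intermediate
15 | 3,4-O-isopropylidene-1-O-trimethylsilyl-ent-quinide | C[Si](C)(C)O[C@]1(C(=O)O2)C[C@@H]3OC(C)(C)O[C@@H]3[C@@H]2C1 | intermediate
16 | 5-O-dimethylaluminium alkoxide of S-tert-butyl 3,4-O-isopropylidene-1-O-trimethylsilyl-ent-thioquinate | C[Si](C)(C)O[C@]1(C(=O)SC(C)(C)C)C[C@@H]2OC(C)(C)O[C@@H]2[C@@H](O[Al](C)C)C1 | intermediate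
17 | S-tert-butyl 5-O-[(E)-3,4-diacetoxycinnamoyl]-3,4-O-isopropylidene-1-O-trimethylsilyl-ent-thioquinate | C[Si](C)(C)O[C@]1(C(=O)SC(C)(C)C)C[C@@H]2OC(C)(C)O[C@@H]2[C@@H](OC(=O)/C=C/c3ccc(OC(C)=O)c(OC(C)=O)c3)C1 | intermediate
18 | protected dimer (ring A: 1-O-TMS, 3,4-acetonide, 5-O-diacetylcaffeoyl; ring B: tert-butyl ester, 3-O-diacetylcaffeoyl, 4,5-epoxide) | C[Si](C)(C)O[C@]1(C(=O)O[C@]4(C(=O)OC(C)(C)C)C[C@H](OC(=O)/C=C/c5ccc(OC(C)=O)c(OC(C)=O)c5)[C@@H]6O[C@@H]6C4)C[C@@H]2OC(C)(C)O[C@@H]2[C@@H](OC(=O)/C=C/c3ccc(OC(C)=O)c(OC(C)=O)c3)C1 | intermediate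
19 | tetra-acetate in which ring B is the 1,5-lactone and ring A the free triol | O[C@]1(C(=O)O[C@]4(C(=O)O5)C[C@H](OC(=O)/C=C/c6ccc(OC(C)=O)c(OC(C)=O)c6)[C@H](O)[C@@H]5C4)C[C@H](O)[C@H](O)[C@@H](OC(=O)/C=C/c3ccc(OC(C)=O)c(OC(C)=O)c3)C1 | intermediate
20 | CNP0107948.1 | O=C(/C=C/c1ccc(O)c(O)c1)O[C@H]1C[C@@](O)(C(=O)O[C@]2(C(=O)O)C[C@H](OC(=O)/C=C/c3ccc(O)c(O)c3)[C@H](O)[C@@H](O)C2)C[C@H](O)[C@@H]1O | target

**Step count.** Total: 12 steps. Longest linear sequence: 10 steps (steps 1–5 and 8–12).

**Steps most likely to fail**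

Step 11. The acyl transfer joins two fully substituted centres and may be too slow; the activated acyl group may lose carbon monoxide, or the Lewis acid may open the ring B epoxide. The fallback activates the nucleophile instead and attaches both caffeoyl groups last; it sets out from 9 and 15 and comes back to the route at 20. Compound 9 is silylated at O3 (TBSCl, imidazole) to the 3-O-TBS epoxide F1. Compound 15 is opened with AlMe3/t-BuSH and the aluminium alkoxide is trapped with TBSOTf/2,6-lutidine to give the 5-O-TBS thioester F2. The potassium alkoxide of F1 (KN(SiMe3)2, THF, −78 °C) attacks F2 to give the silylated diester F3. Buffered fluoride (TBAF/AcOH, 0 °C) removes the three silyl groups to give the triol F4. F4 is acylated without delay at its two secondary hydroxyls with 11 (pyridine, DMAP) to give the bis-caffeoyl ester F5. F5 lacks only the silyl ether of 18 and is taken through the conditions of step 12 to 20.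

Step 2. The β,γ-double bond of 3 may move into conjugation on the Lewis acid, the adduct may close by oxa-Michael addition, or facial discrimination may be poor. The fallback takes C1 from the chiral pool by self-regeneration of the stereocentre; it replaces steps 1 and 2, starts from commercial (S)-malic acid and not from a numbered compound, and comes back at 6. (S)-Malic acid and pivalaldehyde (TsOH, pentane, reflux) give the cis-dioxolanone acid F6. Its dianion (LiN(SiMe3)2, THF, −78 °C) is allylated with allyl bromide anti to the tert-butyl group, with overall retention, to give the allyl dioxolanone F7. The side-chain acid is converted through its chloride into the vinyl ketone F8 by Stille acylation (Bu3SnCH=CH2, PdCl2(PPh3)2 cat.). Aqueous acid (1 M HCl, THF) releases the hydroxy acid F9, and O-tert-butyl-N,N'-diisopropylisourea esterifies it to 6.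

Step 4. Reagent control may be overridden by the substrate, for instance by hydride delivery from boron bound to OH-1, giving the C3 epimer. The fallback makes that epimer on purpose and inverts it; it sets out from 7 and comes back at 8. Compound 7 is reduced with Me4NBH(OAc)3 (MeCN/AcOH, −20 °C), which delivers hydride from the OH-1 face, to the trans-diol F10. Mitsunobu inversion (4-nitrobenzoic acid, PPh3, DIAD) gives the 4-nitrobenzoate F11, and K2CO3/MeOH frees 8.

**Further compounds**
F1 | step 11 | tert-butyl 3-O-(tert-butyldimethylsilyl)-4,5-epoxy-1-hydroxycyclohexane-1-carboxylate | O[C@]1(C(=O)OC(C)(C)C)C[C@H](O[Si](C)(C)C(C)(C)C)[C@@H]2O[C@@H]2C1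
F2 | step 11 | S-tert-butyl 5-O-(tert-butyldimethylsilyl)-3,4-O-isopropylidene-1-O-trimethylsilyl-ent-thioquinate | C[Si](C)(C)O[C@]1(C(=O)SC(C)(C)C)C[C@@H]2OC(C)(C)O[C@@H]2[C@@H](O[Si](C)(C)C(C)(C)C)C1
F3 | step 11 | silylated diester from F1 and F2 | C[Si](C)(C)O[C@]1(C(=O)O[C@]4(C(=O)OC(C)(C)C)C[C@H](O[Si](C)(C)C(C)(C)C)[C@@H]5O[C@@H]5C4)C[C@@H]2OC(C)(C)O[C@@H]2[C@@H](O[Si](C)(C)C(C)(C)C)C1
F4 | step 11 | desilylated triol diester | O[C@]1(C(=O)O[C@]4(C(=O)OC(C)(C)C)C[C@H](O)[C@@H]5O[C@@H]5C4)C[C@@H]2OC(C)(C)O[C@@H]2[C@@H](O)C1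
F5 | step 11 | bis-caffeoyl ester (18 without the silyl ether) | O[C@]1(C(=O)O[C@]4(C(=O)OC(C)(C)C)C[C@H](OC(=O)/C=C/c5ccc(OC(C)=O)c(OC(C)=O)c5)[C@@H]6O[C@@H]6C4)C[C@@H]2OC(C)(C)O[C@@H]2[C@@H](OC(=O)/C=C/c3ccc(OC(C)=O)c(OC(C)=O)c3)C1
F6 | step 2 | cis-2-tert-butyl-5-oxo-1,3-dioxolane-4-acetic acid from (S)-malic acid | CC(C)(C)[C@@H]1OC(=O)[C@H](CC(O)=O)O1
F7 | step 2 | 4-allyl derivative of F6 (allyl trans to tert-butyl) | CC(C)(C)[C@@H]1OC(=O)[C@](CC=C)(CC(O)=O)O1
F8 | step 2 | vinyl ketone from F7 | CC(C)(C)[C@@H]1OC(=O)[C@](CC=C)(CC(=O)C=C)O1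
F9 | step 2 | (2S)-2-hydroxy-4-oxo-2-(prop-2-en-1-yl)hex-5-enoic acid | O[C@](C(=O)O)(CC(=O)C=C)CC=C
F10 | step 4 | tert-butyl (1S,5R)-1,5-dihydroxycyclohex-3-ene-1-carboxylate (hydroxyls trans) | O[C@]1(C(=O)OC(C)(C)C)C[C@@H](O)C=CC1
F11 | step 4 | 5-O-(4-nitrobenzoyl) ester of 8 | O[C@]1(C(=O)OC(C)(C)C)C[C@H](OC(=O)c2ccc(cc2)[N+](=O)[O-])C=CC1
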